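**Retrosynthesis**
- Angustifolin comes from a SmI2 dialdehyde cascade (ketyl radical added 6-endo to an enoate, then aldol). It builds rings C and D, the C8 quaternary centre and stereocentres C9, C11, C13 and C15 in one step. C15-OH is then oxidised and C16 methylenated.
- The dialdehyde comes from ozonolysis of a 4-substituted cyclopentene carried on C8 of a spiro-δ-lactone enoate (C8=C9).
- That enoate comes from intramolecular aldol and dehydration of an ester between C20-OH and a C9 aldehyde. The hydroxy aldehyde comes from an A-ring/acetal built by Diels–Alder of 4-methylbutenolide with a 1-substituted diene, then C10 quaternisation.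
- Ring order: A and the cyclic acetal (Diels–Alder), then the spiro-lactone, then C and D together (cascade).

Assumptions: the C6 OMe is the exo (cis to H-5) thermodynamic acetal, and the C11/C9 configuration is delivered by substrate control in the cascade.

---

**Step 1**
Reactants: 1 (E)-penta-2,4-dien-1-ol
Product: 2 (E)-1-(benzyloxy)penta-2,4-diene
Conditions: NaH, BnBr, TBAI (cat.), THF, 0 °C→rt
Reagents that add atoms: benzyl bromide, BrCc1ccccc1
Why: Williamson etherification gives a benzyl ether that is removed later together with the ring alkene in one hydrogenation.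

**Step 2**
Reactants: 2; 3 4-methylfuran-2(5H)-one
Product: 4 cis-fused bicyclic lactone Diels–Alder adduct
Conditions: chiral (S)-oxazaborolidinium NTf2⁻ Lewis acid (20 mol %), CH2Cl2, –40 °C→rt, 3 d
Reagents that add atoms: none
Why: Diels–Alder gives the "ortho" regiochemistry (diene C1 bonds to the lactone α-carbon C5, the CH2 terminus to the β-carbon C4). Suprafacial addition keeps C19 and C6 cis, which fixes C4/C5 relative to each other, and the catalyst face selects the absolute configuration; C10 is epimerisable and is reset later. Proposed new method: Lewis-acid activation of the lactone carbonyl lowers the LUMO enough for a hindered β,β-disubstituted butenolide to react at a quaternary centre; closest known reaction is the oxazaborolidinium-catalysed enantioselective Diels–Alder of α-substituted acroleins and enones with 1-substituted dienes.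

**Step 3**
Reactants: 4
Product: 5 methyl acetal (exo-OMe)
Conditions: (i) DIBAL-H (1.1 equiv), CH2Cl2, –78 °C; (ii) MeOH, CSA (cat.), rt, one pot
Reagents that add atoms: methanol, CO
Why: DIBAL stops at the lactol, and acid-catalysed acetalisation under thermodynamic control gives the exo-OMe (cis to H-5, anomerically stabilised) methyl acetal (C6), setting that centre.

**Step 4**
Reactants: 5
Product: 6 saturated primary alcohol
Conditions: H2 (1 atm), Pd(OH)2/C, NaHCO3, EtOAc, rt
Reagents that add atoms: none
Why: one hydrogenation reduces the cyclohexene C1=C2 and hydrogenolyses the benzyl ether; the acetal and all stereocentres are untouched.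

**Step 5**
Reactants: 6
Product: 7 aldehyde
Conditions: DMP, NaHCO3, CH2Cl2, 0 °C
Reagents that add atoms: none
Why: buffered Dess–Martin oxidation of the primary alcohol; the only stereocentre α to the aldehyde (C10) is reset in the next step.

**Step 6**
Reactants: 7
Product: 8 2,2-disubstituted propane-1,3-diol (C10 quaternary)
Conditions: 37 % aq HCHO (6 equiv), Ca(OH)2, THF/H2O, 40 °C
Reagents that add atoms: formaldehyde, C=O
Why: aldol at C10–H followed by crossed Cannizzaro reduction by excess formaldehyde gives the quaternary centre bearing two identical CH2OH arms. The C10 configuration is therefore not decided here; it is decided in Step 7.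

**Step 7**
Reactants: 8
Product: 9 hydroxy aldehyde with the C10 configuration of the target (C20-OH cis to the fused acetal ring, CHO trans)
Conditions: TEMPO (10 mol %), PhI(OAc)2 (1.0 equiv), CH2Cl2, 0 °C
Reagents that add atoms: none
Why: the CH2OH arm syn to the cis-fused acetal ring (axial, 1,3-diaxial to C19) is shielded and survives as C20, while the equatorial arm anti to that ring is oxidised and becomes C9. Proposed new method: TEMPO/iodosobenzene diacetate (PIDA) differentiation of diastereotopic neopentyl CH2OH groups by the ring-fusion environment; closest known reaction is the selective TEMPO oxidation of the less hindered primary alcohol of a 1,3-diol.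

**Step 8**
Reactants: 10 3-cyclopentene-1-methanol
Product: 11 (cyclopent-3-en-1-yl)methyl bromide
Conditions: CBr4, PPh3, CH2Cl2, 0 °C
Reagents that add atoms: carbon tetrabromide, BrC(Br)(Br)Br
Why: Appel bromination of a primary alcohol; the cyclopentene is not affected.

**Step 9**
Reactants: 12 tert-butyl acetate; 11
Product: 13 tert-butyl 3-(cyclopent-3-en-1-yl)propanoate
Conditions: LDA, THF, –78 °C; then 11, DMPU, –78→0 °C
Reagents that add atoms: none
Why: alkylation of the ester enolate with a primary bromide; the tert-butyl ester blocks self-condensation.

**Step 10**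
Reactants: 13
Product: 14 3-(cyclopent-3-en-1-yl)propanoic acid
Conditions: TFA, CH2Cl2, rt
Reagents that add atoms: none
Why: acidolysis of the tert-butyl ester by loss of isobutene.

**Step 11**
Reactants: 9; 14
Product: 15 ester of the C20 alcohol with acid 14 (aldehyde retained)
Conditions: 2,4,6-Cl3C6H2COCl, Et3N, THF; then 9, DMAP, toluene, rt
Reagents that add atoms: none
Why: Yamaguchi esterification of the hindered primary alcohol; the aldehyde has no α-H and survives, and all stereocentres are untouched.

**Step 12**
Reactants: 15
Product: 16 β-hydroxy spiro-δ-lactone (C8/C9 stereocentres are removed in Step 13)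
Conditions: LiHMDS (1.2 equiv), THF, –78 °C
Reagents that add atoms: none
Why: the ester enolate closes the six-membered lactone by intramolecular aldol onto the non-enolisable C9 aldehyde (6-(enolexo)-exo-trig).

**Step 13**
Reactants: 16
Product: 17 spiro α,β-unsaturated δ-lactone (C8=C9) carrying the cyclopentenylmethyl group
Conditions: MsCl, Et3N, CH2Cl2, 0 °C; then DBU, rt
Reagents that add atoms: none
Why: mesylation and E1cB elimination through the lactone enolate give the conjugated enoate, the radical acceptor for the cascade.

**Step 14**
Reactants: 17
Product: 18 3-substituted glutaraldehyde (dialdehyde)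
Conditions: O3 (1 equiv, –78 °C, CH2Cl2), then Me2S, –78 °C→rt; use immediately
Reagents that add atoms: ozone, [O-][O+]=O
Why: the cis-disubstituted, electron-rich cyclopentene reacts much faster than the electron-poor trisubstituted enoate, and cleaving a 4-substituted cyclopentene gives a symmetrical CH2CHO/CH2CHO pair on C13.

**Step 15**
Reactants: 18
Product: 19 tetracyclic diol (C11-OH, C15-OH, C16H2)
Conditions: SmI2 (4.5 equiv), HMPA (9 equiv), THF, –78→–20 °C, 1 h; quench with aq Rochelle salt
Reagents that add atoms: none
Why: one aldehyde becomes a ketyl radical that adds 6-endo to C9, the β-carbon of the enoate. The resulting C8 Sm(III) enolate then aldolises 5-exo onto the second aldehyde. This forms rings C and D (bicyclo[3.2.1]octane), the C8 quaternary centre and stereocentres C9, C11, C13 and C15. C13 is desymmetrised by the chiral spiro framework, the ketyl adds to the enoate face opposite the fused acetal ring, and the bridged geometry forces C13, C15 and C8 to be mutually cis. Proposed new method: the same ketyl–enoate/aldol cascade transposed to this acetal-bearing spirolactone; closest known reaction is the Sm(II) ketyl–enoate/aldol cascade used for enmein-type ent-kauranoids.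

**Step 16**
Reactants: 19
Product: 20 C15 ketone (C11-OH retained)
Conditions: DMP (1.05 equiv), NaHCO3, CH2Cl2, 0 °C
Reagents that add atoms: none
Why: C11-OH sits beside the very congested C9 (flanked by quaternary C8 and C10), so the less hindered C15-OH is oxidised selectively; no stereocentre is changed (C15 loses its stereocentre).

**Step 17**
Reactants: 20
Product: 21 Mannich base at C16
Conditions: LiHMDS (2.2 equiv), THF, –78 °C; then CH2=NMe2⁺ I⁻, –78→0 °C
Reagents that add atoms: Eschenmoser's salt, C[N+](C)=C
Why: the only enolisable position of the bridged C15 ketone is C16 (C8 is quaternary), so Mannich aminomethylation is regiospecific; the C16 stereocentre is destroyed in the next step.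

**Step 18**
Reactants: 21
Product: 22 angustifolin
Conditions: MeI (excess), CH2Cl2, rt; then aq NaHCO3, rt
Reagents that add atoms: none (the MeI-derived methyl leaves as Me3N)
Why: quaternisation followed by E1cB/Hofmann-type elimination gives the exocyclic α-methylene ketone, and all other stereocentres are untouched.

---

**Compound list**

| # | Name | SMILES | Role |
|---|---|---|---|
| 1 | (E)-penta-2,4-dien-1-ol | OC/C=C/C=C | starting material |
| 2 | (E)-1-(benzyloxy)penta-2,4-diene | C=C/C=C/COCc1ccccc1 | intermediate |
| 3 | 4-methylfuran-2(5H)-one | CC1=CC(=O)OC1 | starting material |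
| 4 | Diels–Alder adduct (cis-fused lactone) | O=C1OC[C@]2(C)CC=CC(COCc3ccccc3)[C@H]12 | intermediate |
| 5 | exo-methyl acetal | CO[C@H]1OC[C@]2(C)CC=CC(COCc3ccccc3)[C@H]12 | intermediate |
| 6 | saturated primary alcohol | CO[C@H]1OC[C@]2(C)CCCC(CO)[C@H]12 | intermediate |
| 7 | aldehyde | CO[C@H]1OC[C@]2(C)CCCC(C=O)[C@H]12 | intermediate |
| 8 | 1,3-diol (C10 quaternary) | OCC1(CO)CCC[C@@]2(C)CO[C@H](OC)[C@@H]12 | intermediate |
| 9 | hydroxy aldehyde | OC[C@@]1(C=O)CCC[C@@]2(C)CO[C@H](OC)[C@@H]12 | intermediate |
| 10 | 3-cyclopentene-1-methanol | OCC1CC=CC1 | starting material |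
| 11 | (cyclopent-3-en-1-yl)methyl bromide | BrCC1CC=CC1 | intermediate |
| 12 | tert-butyl acetate | CC(=O)OC(C)(C)C | starting material |
| 13 | tert-butyl 3-(cyclopent-3-en-1-yl)propanoate | CC(C)(C)OC(=O)CCC1CC=CC1 | intermediate |
| 14 | 3-(cyclopent-3-en-1-yl)propanoic acid | OC(=O)CCC1CC=CC1 | intermediate |
| 15 | ester-aldehyde | O=C(CCC1CC=CC1)OC[C@@]2(C=O)CCC[C@@]3(C)CO[C@H](OC)[C@@H]23 | intermediate |
| 16 | β-hydroxy spirolactone | O=C1OC[C@@]2(C(O)C1CC3CC=CC3)CCC[C@@]4(C)CO[C@H](OC)[C@@H]24 | intermediate |
| 17 | spiro unsaturated lactone | O=C1OC[C@@]2(C=C1CC3CC=CC3)CCC[C@@]4(C)CO[C@H](OC)[C@@H]24 | intermediate |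
| 18 | dialdehyde | O=C1OC[C@@]2(C=C1CC(CC=O)CC=O)CCC[C@@]3(C)CO[C@H](OC)[C@@H]23 | intermediate |
| 19 | cascade diol (C11-OH, C15-OH) | C1C(O)[C@]23C[C@H]1C[C@@H](O)[C@H]2[C@@]1(CCC[C@@]2(C)CO[C@H](OC)[C@H]21)COC3=O | intermediate |
| 20 | C15 ketone | C1C(=O)[C@]23C[C@H]1C[C@@H](O)[C@H]2[C@@]1(CCC[C@@]2(C)CO[C@H](OC)[C@H]21)COC3=O | intermediate |
| 21 | Mannich base | CN(C)CC1C(=O)[C@]23C[C@H]1C[C@@H](O)[C@H]2[C@@]1(CCC[C@@]2(C)CO[C@H](OC)[C@H]21)COC3=O | intermediate |
| 22 | angustifolin | C=C1C(=O)[C@]23C[C@H]1C[C@@H](O)[C@H]2[C@@]1(CCC[C@@]2(C)CO[C@H](OC)[C@H]21)COC3=O | target |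

---

**Totals:** 18 steps; longest linear sequence 15 steps (1→7, then 11→18).

**Three steps most likely to fail**
1. **Step 15 (SmI2 cascade).** The ketyl must add to a hindered β-carbon next to a quaternary centre, and the aldol and the C11/C9 stereochemistry must follow the target. Fallback: split it into a SmI2 6-endo ketyl cyclisation of a mono-aldehyde/mono-acetal substrate, then close ring D separately by Pd(II)-mediated oxidative cyclisation of a silyl ketene acetal onto a 1,1-disubstituted alkene.
2. **Step 2 (asymmetric Diels–Alder of the β,β-disubstituted butenolide).** Both reactivity and enantioselectivity are uncertain. Fallback: use an Evans N-enoyl oxazolidinone of (Z)-4-silyloxy-3-methylbut-2-enoic acid with Et2AlCl as the dienophile, then lactonise. Alternatively, run a racemic high-pressure Diels–Alder and resolve diol 8 enzymatically by lipase acylation.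
3. **Step 7 (diol desymmetrisation that fixes C10).** The selectivity may be poor or give over-oxidation. Fallback: deliver C20 intramolecularly from the top face. Convert the lactol to an O–CH2–Cl acetal and alkylate the C9-derived enolate to close a C5–C6–O–C20–C10 cage, then open it with MeOH/H⁺ to give the C6 methyl acetal and free C20-OH.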